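**Assumption:** the C1 and C4 carbinol centres of intermediates 12–19 are carried as epimer mixtures, because both are later destroyed (C1 oxidised, C4 ionised). The target SMILES is read as (2S,3S,4R): 2,3-cis dimethyl, 3,4-trans methyl/aryl.

## Retrosynthetic overview

1. Schisandrone ⇐ its 7-O-benzyl ether ⇐ the C1 alcohol (as pivalate). The C1 ketone is unveiled only at the end under neutral conditions, so the epimerisable cis-2-methyl centre never meets acid or base.
2. The central ring is the only ring made (both arenes are bought). It is closed by intramolecular Friedel–Crafts alkylation, C4–C4a: a veratryl-stabilised C4 cation is attacked by ring A para to OBn, setting C4 trans to the C3 methyl.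
3. The cyclisation precursor ⇐ C4 aldehyde + veratryl Grignard ⇐ alkene cleavage; ring A is attached at C1 by aryllithium addition to a Weinreb amide.
4. The anti-2,3-dimethyl acid ⇐ Ireland–Claisen rearrangement of an (R,E)-pent-3-en-2-yl propanoate (1,3-chirality transfer sets C2 and C3).
5. The (R)-allylic alcohol ⇐ ketoreductase reduction of achiral (E)-pent-3-en-2-one (first stereocentre).

## Forward route

**Step 1**
Reactants: 1, (E)-pent-3-en-2-one
Product: 2, (R,E)-pent-3-en-2-ol
Conditions: (R)-selective ketoreductase (Lactobacillus brevis-type NADPH-dependent alcohol dehydrogenase), NADP+ (cat.), i-PrOH, MgCl2, phosphate buffer pH 7, 30 °C; MTBE extraction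
Reagents that add atoms: none
Why: Enzymatic asymmetric 1,2-reduction of a prochiral methyl ketone; the anti-Prelog enzyme delivers hydride to one carbonyl face to give the (R)-carbinol (expected >99% ee) without touching the C=C.

**Step 2**
Reactants: 2, (R,E)-pent-3-en-2-ol; 3, propanoyl chloride
Product: 4, (R,E)-pent-3-en-2-yl propanoate
Conditions: EtCOCl, Et3N, DMAP (cat.), CH2Cl2, 0 °C → rt
Reagents that add atoms: propanoyl chloride, CCC(=O)Cl
Why: Simple O-acylation that does not touch the carbinol stereocentre.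

**Step 3**
Reactants: 4, (R,E)-pent-3-en-2-yl propanoate
Product: 5, (2S,3S,E)-2,3-dimethylhex-4-enoic acid
Conditions: LDA, THF, −78 °C; TMSCl/Et3N, −78 °C → rt, then 50 °C; aq. NaOH, then HCl
Reagents that add atoms: none
Why: Ireland–Claisen rearrangement; the kinetic E(O)-enolate (THF, no HMPA) and the E-alkene react through a chair with the carbinol methyl equatorial, giving the anti (2S,3S) acid by 1,3-chirality transfer (expected dr about 9:1; the minor syn isomer is removed at 11).

**Step 4**
Reactants: 5, (2S,3S,E)-2,3-dimethylhex-4-enoic acid; 6, N,O-dimethylhydroxylamine hydrochloride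
Product: 7, (2S,3S,E)-N-methoxy-N,2,3-trimethylhex-4-enamide
Conditions: CDI, CH2Cl2, rt; then MeNH(OMe)·HCl, rt
Reagents that add atoms: N,O-dimethylhydroxylamine hydrochloride, CNOC.Cl
Why: Weinreb amide formation via the acyl imidazolide, mild enough not to epimerise C2.

**Step 5**
Reactants: 8, 5-bromo-2-methoxyphenol; 9, benzyl bromide
Product: 10, 2-(benzyloxy)-4-bromo-1-methoxybenzene
Conditions: BnBr, K2CO3, DMF, rt
Reagents that add atoms: benzyl bromide, BrCc1ccccc1
Why: Williamson etherification; benzyl protects the future 7-OH and is removable by neutral hydrogenolysis.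

**Step 6**
Reactants: 7, the Weinreb amide; 10, 2-(benzyloxy)-4-bromo-1-methoxybenzene
Product: 11, (2S,3S,E)-1-[3-(benzyloxy)-4-methoxyphenyl]-2,3-dimethylhex-4-en-1-one
Conditions: 10, n-BuLi, THF, −78 °C; then 7, −78 → −20 °C; aq. NH4Cl
Reagents that add atoms: aryllithium from 10, COc1ccc([Li])cc1OCc1ccccc1
Why: Br–Li exchange then Weinreb ketone synthesis; the chelated tetrahedral intermediate stops at the ketone and shields the α-centre until the cold quench.

**Step 7**
Reactants: 11, the aryl ketone
Product: 12, (1RS,2S,3S,E)-1-[3-(benzyloxy)-4-methoxyphenyl]-2,3-dimethylhex-4-en-1-ol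
Conditions: NaBH4, CeCl3·7H2O, MeOH, −20 → 0 °C
Reagents that add atoms: none
Why: Luche-type carbonyl reduction under near-neutral conditions takes C1 out of the ketone level at once, so C2 cannot enolise; the C1 configuration is irrelevant.

**Step 8**
Reactants: 12, the benzylic alcohol; 13, pivaloyl chloride
Product: 14, (1RS,2S,3S,E)-1-[3-(benzyloxy)-4-methoxyphenyl]-2,3-dimethylhex-4-en-1-yl pivalate
Conditions: PivCl, DMAP, pyridine, CH2Cl2, rt → 40 °C
Reagents that add atoms: pivaloyl chloride, CC(C)(C)C(=O)Cl
Why: Acylation gives a hindered, non-participating ester that survives the Grignard step and is far harder to ionise than a free benzylic alcohol.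

**Step 9**
Reactants: 14, the alkenyl pivalate
Product: 15, (1RS,2S,3R)-1-[3-(benzyloxy)-4-methoxyphenyl]-2,3-dimethyl-4-oxobutyl pivalate
Conditions: OsO4 (cat.), NaIO4, 2,6-lutidine, dioxane/H2O, rt; used crude
Reagents that add atoms: osmium tetroxide, O=[Os](=O)(=O)=O, reoxidised by sodium periodate, [Na+].[O-]I(=O)(=O)=O (source of the aldehyde oxygen)
Why: Lemieux–Johnson cleavage of the disubstituted alkene (acetaldehyde lost) spares the electron-rich arene; the lutidine buffer limits epimerisation of the α-centre. The C3 descriptor changes to R only because CIP priorities change.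

**Step 10**
Reactants: 15, the aldehyde; 16, 4-bromo-1,2-dimethoxybenzene
Product: 17, (1RS,2S,3R,4RS)-1-[3-(benzyloxy)-4-methoxyphenyl]-4-(3,4-dimethoxyphenyl)-4-hydroxy-2,3-dimethylbutyl pivalate
Conditions: 16, Mg, THF; then 15, THF, −78 °C; aq. NH4Cl quench at −78 °C
Reagents that add atoms: 3,4-dimethoxyphenylmagnesium bromide from 16, COc1ccc([Mg]Br)cc1OC
Why: Grignard 1,2-addition is chemoselective for the aldehyde over the pivalate at −78 °C, and the cold quench prevents acyl migration; the C4 configuration is irrelevant.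

**Step 11**
Reactants: 17, the C4 carbinol
Product: 18, (1RS,2S,3S,4R)-7-(benzyloxy)-4-(3,4-dimethoxyphenyl)-6-methoxy-2,3-dimethyl-1,2,3,4-tetrahydronaphthalen-1-yl pivalate
Conditions: BF3·OEt2, CH2Cl2, −78 → −20 °C; cold NaHCO3 quench
Reagents that add atoms: none
Why: Intramolecular Friedel–Crafts alkylation; the free veratryl carbinol should ionise well before the C1 pivalate, and ring A attacks para to OBn. The cation reacts through its A(1,3)-minimised conformer with the tethered arene entering anti to the C3 methyl, so both C4 epimers converge on the 3,4-trans (4R) ring.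

**Step 12**
Reactants: 18, the tetralin pivalate
Product: 19, (1RS,2S,3S,4R)-7-(benzyloxy)-4-(3,4-dimethoxyphenyl)-6-methoxy-2,3-dimethyl-1,2,3,4-tetrahydronaphthalen-1-ol
Conditions: LiAlH4, THF, 0 °C
Reagents that add atoms: none
Why: Reductive ester cleavage; no epimerisable centre exists at this stage.

**Step 13**
Reactants: 19, the tetralol
Product: 20, (2S,3S,4R)-7-(benzyloxy)-4-(3,4-dimethoxyphenyl)-6-methoxy-2,3-dimethyl-3,4-dihydronaphthalen-1(2H)-one
Conditions: Dess–Martin periodinane, NaHCO3, CH2Cl2, 0 °C → rt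
Reagents that add atoms: none
Why: Buffered Dess–Martin oxidation converts both C1 epimers to the ketone without enolising the kinetically set cis-2-methyl centre.

**Step 14**
Reactants: 20, O-benzylschisandrone
Product: 21, schisandrone, (2S,3S,4R)-4-(3,4-dimethoxyphenyl)-7-hydroxy-6-methoxy-2,3-dimethyl-3,4-dihydronaphthalen-1(2H)-one
Conditions: H2 (1 atm), 10% Pd/C, EtOAc, rt
Reagents that add atoms: none
Why: Neutral hydrogenolysis of the aryl benzyl ether frees the 7-OH without epimerising C2 or reducing the electron-rich aryl ketone.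

## Compound list

1 | (E)-pent-3-en-2-one | C/C=C/C(C)=O | starting material
2 | (R,E)-pent-3-en-2-ol | C[C@@H](O)/C=C/C | intermediate
3 | propanoyl chloride | CCC(=O)Cl | starting material
4 | (R,E)-pent-3-en-2-yl propanoate | CCC(=O)O[C@H](C)/C=C/C | intermediate
5 | (2S,3S,E)-2,3-dimethylhex-4-enoic acid | OC(=O)[C@@H](C)[C@@H](C)/C=C/C | intermediate
6 | N,O-dimethylhydroxylamine hydrochloride | CNOC.Cl | starting material
7 | (2S,3S,E)-N-methoxy-N,2,3-trimethylhex-4-enamide | CON(C)C(=O)[C@@H](C)[C@@H](C)/C=C/C | intermediate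
8 | 5-bromo-2-methoxyphenol | COc1ccc(Br)cc1O | starting material
9 | benzyl bromide | BrCc1ccccc1 | starting material
10 | 2-(benzyloxy)-4-bromo-1-methoxybenzene | COc1ccc(Br)cc1OCc1ccccc1 | intermediate
11 | (2S,3S,E)-1-[3-(benzyloxy)-4-methoxyphenyl]-2,3-dimethylhex-4-en-1-one | COc1ccc(cc1OCc1ccccc1)C(=O)[C@@H](C)[C@@H](C)/C=C/C | intermediate
12 | (1RS,2S,3S,E)-1-[3-(benzyloxy)-4-methoxyphenyl]-2,3-dimethylhex-4-en-1-ol | COc1ccc(cc1OCc1ccccc1)C(O)[C@@H](C)[C@@H](C)/C=C/C | intermediate
13 | pivaloyl chloride | CC(C)(C)C(=O)Cl | starting material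
14 | (1RS,2S,3S,E)-1-[3-(benzyloxy)-4-methoxyphenyl]-2,3-dimethylhex-4-en-1-yl pivalate | COc1ccc(cc1OCc1ccccc1)C(OC(=O)C(C)(C)C)[C@@H](C)[C@@H](C)/C=C/C | intermediate
15 | (1RS,2S,3R)-1-[3-(benzyloxy)-4-methoxyphenyl]-2,3-dimethyl-4-oxobutyl pivalate | COc1ccc(cc1OCc1ccccc1)C(OC(=O)C(C)(C)C)[C@@H](C)[C@@H](C)C=O | intermediate
16 | 4-bromo-1,2-dimethoxybenzene | COc1ccc(Br)cc1OC | starting material
17 | (1RS,2S,3R,4RS)-1-[3-(benzyloxy)-4-methoxyphenyl]-4-(3,4-dimethoxyphenyl)-4-hydroxy-2,3-dimethylbutyl pivalate | COc1ccc(cc1OCc1ccccc1)C(OC(=O)C(C)(C)C)[C@@H](C)[C@@H](C)C(O)c1ccc(OC)c(OC)c1 | intermediate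
18 | (1RS,2S,3S,4R)-7-(benzyloxy)-4-(3,4-dimethoxyphenyl)-6-methoxy-2,3-dimethyl-1,2,3,4-tetrahydronaphthalen-1-yl pivalate | COc1cc2c(cc1OCc1ccccc1)C(OC(=O)C(C)(C)C)[C@@H](C)[C@@H](C)[C@@H]2c1ccc(OC)c(OC)c1 | intermediate
19 | (1RS,2S,3S,4R)-7-(benzyloxy)-4-(3,4-dimethoxyphenyl)-6-methoxy-2,3-dimethyl-1,2,3,4-tetrahydronaphthalen-1-ol | COc1cc2c(cc1OCc1ccccc1)C(O)[C@@H](C)[C@@H](C)[C@@H]2c1ccc(OC)c(OC)c1 | intermediate
20 | (2S,3S,4R)-7-(benzyloxy)-4-(3,4-dimethoxyphenyl)-6-methoxy-2,3-dimethyl-3,4-dihydronaphthalen-1(2H)-one | COc1cc2c(cc1OCc1ccccc1)C(=O)[C@@H](C)[C@@H](C)[C@@H]2c1ccc(OC)c(OC)c1 | intermediate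
21 | schisandrone | COc1cc2c(cc1O)C(=O)[C@@H](C)[C@@H](C)[C@@H]2c1ccc(OC)c(OC)c1 | target

## Summary

Total steps: 14.
Longest linear sequence: 13 (steps 1–4 and 6–14; step 5 is a one-step side branch).

Three steps most likely to fail:

1. **Step 11 (cationic ring closure).** The C1 benzylic pivalate may also ionise, leading to elimination to a dihydronaphthalene or attack by the wrong ring. Fallback: remove the second ionisable C–O altogether by carrying C1 at the ketone level as a 1,3-dithiolane (with the C4 aldehyde held as a dimethyl acetal from the Weinreb amide stage), run the same C4-cation cyclisation, and unmask oxidatively with PhI(OCOCF3)2.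
2. **Step 3 (Ireland–Claisen).** Anti:syn selectivity is only about 9:1 and depends on enolate geometry. Fallback: obtain the anti-2,3-dimethyl unit with fixed relative configuration by lipase-catalysed desymmetrisation (vinyl acetate) of meso-2,3-dimethylbutane-1,4-diol, then elaborate the two CH2OH termini one at a time by oxidation and aryl addition.
3. **Step 1 (enzymatic reduction).** The small, volatile, water-miscible enone may be poorly accepted or hard to isolate. Fallback: make the same carbinol by Noyori asymmetric transfer hydrogenation of pent-3-yn-2-one, followed by LiAlH4 trans-reduction of the propargylic alcohol to the (E)-allylic alcohol.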